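## The problem

The target is an oxolane (O1, C2–C5) carrying a 4-hydroxy-3-methoxyphenyl group at C2, a hydroxymethyl group at C3 and, at C4, a carbinol carbon C7' that bears a 3,4-dihydroxyphenyl ring; C5 is an unsubstituted CH2. The three ring stereocentres (2S,3R,4S) are all-trans: the C2 aryl group and the C4 side chain lie on one face and the C3 hydroxymethyl group on the other. The fourth stereocentre, C7' (R), lies outside the ring.

The stereocentres differ in how they can be controlled. C3 can be left to thermodynamics while its substituent is at the carboxyl oxidation level. C2 can take its configuration from C4 if hydrogen is added to a ring that is flat at C2 and C3. C4 has no neighbour to learn from and has to be bought as a stereocentre. C7' sits on a freely rotating bond and is better set by a reagent than by the ring.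

The fragile features are the catechol and the two benzylic C–O bonds (C2–O1 and C7'–OH). Each is para to a phenolic oxygen, ionises easily in acid and can be hydrogenolysed, so the late steps must be neutral or basic and the phenols must stay masked to the end.

The feature that opens the problem is the unit O1–C2(aryl)–C3 with a carboxyl-level carbon on C3. Written with a C2=C3 double bond it is a 2-aryl-4,5-dihydrofuran-3-carboxylate, the ring-expanded isomer of a 1-aroylcyclopropane-1-carboxylate whose ring carbons are C3, C4 and C5. Because C5 is a bare CH2, a nucleophile can open the three-membered ring there and the ketone oxygen can then close O1–C5, with C4 as the only ring stereocentre that has to be carried.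

## Retrosynthesis

**Unmasking.** The last bonds made are the three phenolic O–H bonds and the C7' O–H bond. Target 22 is traced to the tribenzyl ether 21 (hydrogenolysis over Pd/C in neutral solvent) and 21 to the silyl ether 20 (fluoride). Acid-labile masks were rejected because acid would ionise C7'. The forward steps must spare the two benzylic C–O bonds.

**C3 and C2.** The hydroxymethyl group of 20 comes from the tert-butyl ester 19. Ester 19 is the C3 epimer of the all-cis ester 18, and 18 arises by adding hydrogen across C2=C3 of dihydrofuran 17. Cutting the C2–H and C3–H bonds removes two stereocentres at once. The forward steps need hydrogen delivery anti to the C4 side chain (this fixes C2) and a base-mediated equilibration that moves the ester trans to both neighbours.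

**Key disconnection.** In 17 the O1–C5 bond is cut and C3–C5 is reconnected, which gives the aroyl cyclopropane 15. The neighbouring cuts at C2–C3 or C4–C5 would need an intermolecular C–C bond formation with control at C4. This cut instead turns the heterocycle into a carbocycle whose only ring stereocentre to be carried forward is C4. The forward step needs a nucleophile to open the cyclopropane at C5 and not at C4.

**Guaiacyl ketone.** The bond between the ketone carbon and the guaiacyl ring of 15 is cut to the N-methoxy-N-methylamide 12 and the aryllithium 14, made from bromide 13. An amide of this type stops cleanly at the ketone. The neighbouring tert-butyl ester is chosen as the second carboxyl because it does not compete for the aryllithium.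

**C7'.** Silyl ether 12 comes from the (R)-carbinol 11, and 11 from the aryl ketone 10 by reagent-controlled reduction. Ketone 10 comes from the epimeric alcohols 9, formed from aldehyde 6 and the Grignard reagent 8 (from bromide 7). The C7'–aryl bond is cut here rather than later so that C7' is settled while only one ketone is present in the molecule.

**Cyclopropane and C4.** Aldehyde 6 is the oxidation product of the hydroxy amide 5, which comes from aminolysis of the bicyclic lactone 4. The lactone is what allows the two carboxyl groups of a malonate to be told apart. Lactone 4 is cut at C3–C4 and C3–C5 to di-tert-butyl malonate 1 and (R)-epichlorohydrin 2, through epoxide 3. This places C4 in the chiral pool.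

## Roads not taken

**Alternative 1:** The cut is C2–C3 together with the acyl C–O bond of a lactone in which C5 is still a carbonyl carbon. Forward, aldehyde A1 and the γ-substituted 2-(methoxycarbonyl)allylboronate A2 would react through a closed chair transition state, and the boron alkoxide would lactonise to the trans α-methylene lactone A3.

- Merits: the C2/C3 trans relationship is set in one convergent step from two simple partners. In this respect the road is better than the chosen plan, which needs a hydrogenation and an epimerisation for the same relationship.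
- Weak points: in A3, C5 is a carbonyl, C4 is sp2 and C7' is a bare methylene terminus. After the key step an aryl group and an (R)-hydroxyl must be placed on C7', C4–H must be set trans to C3, and the lactone carbonyl must be taken down to CH2 next to a benzylic 2-aryl ether. None of these is relayed reliably from C2 and C3. Absolute control also needs a chiral boron reagent or catalyst.
- Comparison: the chosen plan is longer before the ring exists. Against that it has C4 from (R)-epichlorohydrin, C7' set by a reagent on a simple ketone, and C5 at the right oxidation level from the start.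

**Alternative 2:** The cuts are O1–C5, C4–C5 and C7'–O. Forward, the homoallylic alcohol A4 and formaldehyde A5 would form an oxocarbenium ion on the C2 oxygen, the E-styrene would attack through C4 to close the oxolane, and acetate would capture the C7' cation to give the pentaacetate A6.

- Merits: this is the most step-economic road. The ring, C4 and C7' appear in one operation, and A6 is one ester cleavage from the target. On step count it is clearly better than the chosen plan.
- Weak points: closure through the proximal alkene carbon competes with the usual six-membered mode. C7' passes through a free benzylic cation, so its capture from one face is not assured. The oxocarbenium ion sits on a benzylic, electron-rich C2, which invites oxonia-Cope scrambling of C2 and C3. A4 itself already holds two stereocentres and an E-alkene that need their own synthesis.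
- Comparison: the chosen plan avoids any cation at C2 or C7' and sets each stereocentre by an independent, well-understood element.

**Alternative 3:** The cuts are C2–C3 and C4–C5, with O1–C2 formed by acetalisation. Forward, aldehyde A1 and the primary hydroxyl of the tertiary allylic diol A7 would give an oxocarbenium ion, the E-alkene would attack it (C2–C3), and a pinacol shift of C5 from C7' to C4 would contract the ring to the all-trans 4-aroyl oxolane A8.

- Merits: three contiguous ring stereocentres and two C–C bonds form in one step from fragments of similar size. This is more convergent than the chosen plan, and the all-trans arrangement comes directly.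
- Weak points: A7 must be made as a single enantiomer, and the absolute sense of the transfer depends on whether the aryl group or the oxygen at C7' sits equatorial in the chair (A7 is drawn as R for an equatorial aryl group). C7' emerges as a ketone, so its configuration still has to be set late, by reduction. A Lewis acid must act on an electron-rich aryl aldehyde in the presence of benzyl ethers.
- Comparison: the chosen plan has a longer linear sequence. Against that it has C4 of certain configuration, C7' set early on a simple substrate, and a key step that runs under neutral, Lewis-acid-free conditions.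

Key step: step 9

Remark on the chemistry: lactone 4 is taken to form by attack of the malonate anion at the CH2 terminus of epoxide 2 followed by epoxide transposition (the usual course); this is what correlates (R)-epichlorohydrin with the (S) configuration needed at C4. Ring atoms are numbered O1, C2 (guaiacyl), C3, C4, C5 throughout, and the carbinol carbon is C7'.

## Route

Step 1
Reactants: 1 di-tert-butyl malonate; 2 (R)-epichlorohydrin
Product: 4 tert-butyl (1R,5R)-2-oxo-3-oxabicyclo[3.1.0]hexane-1-carboxylate, via epoxy malonate 3 (not isolated)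
Conditions: KOtBu (1.1 equiv), tBuOH, 50 °C then reflux
Reagents that add atoms: none
Why: Malonate–epichlorohydrin cyclopropanation with lactonisation: the malonate anion opens the epoxide at CH2, the chlorohydrin alkoxide closes to the transposed epoxide 3, and the re-formed malonate anion opens 3 at its stereocentre by 3-exo-tet attack with inversion, which fixes the cyclopropane CH (later C4) before the alkoxide lactonises on the cis ester. Direct displacement of chloride would lead to the enantiomer, so the enantiomeric purity of 4 should be checked here.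

Step 2
Reactants: 4 tert-butyl (1R,5R)-2-oxo-3-oxabicyclo[3.1.0]hexane-1-carboxylate
Product: 5 tert-butyl (1R,2R)-2-(hydroxymethyl)-1-[methoxy(methyl)carbamoyl]cyclopropane-1-carboxylate
Conditions: MeNHOMe·HCl, AlMe3, CH2Cl2, 0 °C to rt; Rochelle salt work-up
Reagents that add atoms: N,O-dimethylhydroxylamine hydrochloride, CNOC.Cl
Why: Weinreb aminolysis of a lactone by the aluminium amide; the strained γ-lactone carbonyl reacts while the tert-butyl ester is inert, so the two malonate carboxyl groups are differentiated and the CH2OH arm is released without touching a stereocentre.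

Step 3
Reactants: 5 tert-butyl (1R,2R)-2-(hydroxymethyl)-1-[methoxy(methyl)carbamoyl]cyclopropane-1-carboxylate
Product: 6 tert-butyl (1R,2R)-2-formyl-1-[methoxy(methyl)carbamoyl]cyclopropane-1-carboxylate
Conditions: Dess–Martin periodinane, NaHCO3, CH2Cl2, 0 °C to rt; used at once
Reagents that add atoms: none
Why: Dess–Martin oxidation of a primary alcohol under buffered conditions; a formyl group on a cyclopropane carbon enolises reluctantly, so the C4 stereocentre should not be at risk.

Step 4
Reactants: 6 tert-butyl (1R,2R)-2-formyl-1-[methoxy(methyl)carbamoyl]cyclopropane-1-carboxylate; 7 1,2-bis(benzyloxy)-4-bromobenzene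
Product: 9 tert-butyl (1R,2R)-2-{[3,4-bis(benzyloxy)phenyl](hydroxy)methyl}-1-[methoxy(methyl)carbamoyl]cyclopropane-1-carboxylate (both carbinol epimers), via arylmagnesium bromide 8 (not isolated)
Conditions: 7, Mg, THF, 40 °C; then 6, THF, −78 °C; sat. NH4Cl at −78 °C
Reagents that add atoms: none
Why: Grignard addition to an aldehyde, which at −78 °C is far more electrophilic than the amide or the tert-butyl ester; the carbinol configuration is irrelevant because step 5 erases it, and the cold quench is meant to keep the magnesium alkoxide from closing onto the cis amide.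

Step 5
Reactants: 9 tert-butyl (1R,2R)-2-{[3,4-bis(benzyloxy)phenyl](hydroxy)methyl}-1-[methoxy(methyl)carbamoyl]cyclopropane-1-carboxylate
Product: 10 tert-butyl (1R,2R)-2-[3,4-bis(benzyloxy)benzoyl]-1-[methoxy(methyl)carbamoyl]cyclopropane-1-carboxylate
Conditions: Dess–Martin periodinane, NaHCO3, CH2Cl2, 0 °C to rt
Reagents that add atoms: none
Why: Dess–Martin oxidation of a secondary benzylic alcohol; both epimers of 9 converge on one aryl cyclopropyl ketone.

Step 6
Reactants: 10 tert-butyl (1R,2R)-2-[3,4-bis(benzyloxy)benzoyl]-1-[methoxy(methyl)carbamoyl]cyclopropane-1-carboxylate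
Product: 11 tert-butyl (1R,2R)-2-{(R)-[3,4-bis(benzyloxy)phenyl](hydroxy)methyl}-1-[methoxy(methyl)carbamoyl]cyclopropane-1-carboxylate
Conditions: (S)-2-methyl-CBS-oxazaborolidine (20 mol %), BH3·SMe2, THF, −20 °C; MeOH quench, cold work-up
Reagents that add atoms: none
Why: Corey–Bakshi–Shibata reduction of an aryl alkyl ketone: the aryl ring is read as the large group and the cyclopropyl carbon as the small one, so the (S)-catalyst should deliver hydride to the face that gives the (R)-carbinol C7' under reagent control; at this temperature the amide and ester are not expected to be reduced.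

Step 7
Reactants: 11 tert-butyl (1R,2R)-2-{(R)-[3,4-bis(benzyloxy)phenyl](hydroxy)methyl}-1-[methoxy(methyl)carbamoyl]cyclopropane-1-carboxylate
Product: 12 tert-butyl (1R,2R)-2-{(R)-[3,4-bis(benzyloxy)phenyl][(tert-butyldimethylsilyl)oxy]methyl}-1-[methoxy(methyl)carbamoyl]cyclopropane-1-carboxylate
Conditions: TBSOTf, 2,6-lutidine, CH2Cl2, −78 °C
Reagents that add atoms: tert-butyldimethylsilyl trifluoromethanesulfonate, CC(C)(C)[Si](C)(C)OS(=O)(=O)C(F)(F)F
Why: Silylation of a secondary alcohol with the silyl triflate, fast enough at −78 °C to precede lactonisation of the hydroxy amide; the tert-butyl ester tolerates the reagent at this temperature.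

Step 8
Reactants: 12 tert-butyl (1R,2R)-2-{(R)-[3,4-bis(benzyloxy)phenyl][(tert-butyldimethylsilyl)oxy]methyl}-1-[methoxy(methyl)carbamoyl]cyclopropane-1-carboxylate; 13 1-(benzyloxy)-4-bromo-2-methoxybenzene
Product: 15 tert-butyl (1R,2R)-1-[4-(benzyloxy)-3-methoxybenzoyl]-2-{(R)-[3,4-bis(benzyloxy)phenyl][(tert-butyldimethylsilyl)oxy]methyl}cyclopropane-1-carboxylate, via aryllithium 14 (not isolated)
Conditions: 13, nBuLi, THF, −78 °C; then 12, −78 to −30 °C; sat. NH4Cl
Reagents that add atoms: none
Why: Weinreb ketone synthesis: bromine–lithium exchange gives 14, which adds once to the N-methoxy-N-methylamide to form a chelated tetrahedral intermediate that releases the ketone only on quench; the tert-butyl ester does not compete at low temperature, and the ketone ends up cis to the side chain, which is of no consequence.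

Step 9
Reactants: 15 tert-butyl (1R,2R)-1-[4-(benzyloxy)-3-methoxybenzoyl]-2-{(R)-[3,4-bis(benzyloxy)phenyl][(tert-butyldimethylsilyl)oxy]methyl}cyclopropane-1-carboxylate
Product: 17 tert-butyl (4S)-2-[4-(benzyloxy)-3-methoxyphenyl]-4-{(R)-[3,4-bis(benzyloxy)phenyl][(tert-butyldimethylsilyl)oxy]methyl}-4,5-dihydrofuran-3-carboxylate, via ring-opened iodo enolate 16 (not isolated)
Conditions: NaI (1.5 equiv), DMF, 80 °C
Reagents that add atoms: none
Why: Iodide attacks the unsubstituted ring carbon C5 from the rear in a homoconjugate substitution, which breaks C3–C5 and releases the β-keto ester enolate 16. Alkylation of 16 on carbon only returns 15 (3-exo-tet, reversible), whereas attack of the ketone oxygen on C5 with loss of iodide (5-exo-tet) closes the one new ring, the conjugated and unstrained dihydrofuran 17, which should be the thermodynamic sink. The closest known reaction type is the halide- or amine-promoted Cloke–Wilson rearrangement of 1-acylcyclopropane-1-carboxylates and 1,1-diacylcyclopropanes to 2,3-dihydrofurans. No stereocentre is formed: C4 is a spectator of both substitutions at C5, C7' lies outside the reacting atoms, and the quaternary cyclopropane carbon becomes sp2, so its configuration does not matter. The selectivity needed is cleavage of C3–C5 rather than C3–C4, which would give the 5-substituted isomer. It is secured by the α-branched silyloxybenzyl group on C4, which blocks rear-side approach and, through its β-oxygen, disfavours charge build-up at C4, and by the absence of any Lewis acid that could loosen the C3–C4 bond. Nucleophiles are known to open bicyclic lactones of type 4 at the ring CH2 for the same reasons. The neutral medium should leave the benzyl ethers, the silyl ether and the tert-butyl ester untouched.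

Step 10
Reactants: 17 tert-butyl (4S)-2-[4-(benzyloxy)-3-methoxyphenyl]-4-{(R)-[3,4-bis(benzyloxy)phenyl][(tert-butyldimethylsilyl)oxy]methyl}-4,5-dihydrofuran-3-carboxylate
Product: 18 tert-butyl (2S,3R,4S)-2-[4-(benzyloxy)-3-methoxyphenyl]-4-{(R)-[3,4-bis(benzyloxy)phenyl][(tert-butyldimethylsilyl)oxy]methyl}oxolane-3-carboxylate
Conditions: H2 (3 atm), PtO2, EtOAc, rt
Reagents that add atoms: none
Why: Heterogeneous hydrogenation adds both hydrogens cis from the face opposite the bulky C4 side chain, which sets C2 (S) with the aryl group cis to that side chain and leaves the C3 ester for the moment cis to both neighbours. Platinum is chosen over palladium because in ethyl acetate it saturates alkenes without readily cleaving aryl benzyl ethers or benzylic C–O bonds.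

Step 11
Reactants: 18 tert-butyl (2S,3R,4S)-2-[4-(benzyloxy)-3-methoxyphenyl]-4-{(R)-[3,4-bis(benzyloxy)phenyl][(tert-butyldimethylsilyl)oxy]methyl}oxolane-3-carboxylate
Product: 19 tert-butyl (2S,3S,4S)-2-[4-(benzyloxy)-3-methoxyphenyl]-4-{(R)-[3,4-bis(benzyloxy)phenyl][(tert-butyldimethylsilyl)oxy]methyl}oxolane-3-carboxylate
Conditions: KOtBu (0.5 equiv), THF–tBuOH, 0 °C to rt
Reagents that add atoms: none
Why: Base-mediated epimerisation α to an ester: the all-cis isomer sheds two cis interactions on going to the 2,3-trans-3,4-trans isomer, which should dominate at equilibrium. tert-Butoxide avoids transesterification, and ring opening by β-elimination of O1 would be the reverse of a disfavoured 5-endo-trig closure.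

Step 12
Reactants: 19 tert-butyl (2S,3S,4S)-2-[4-(benzyloxy)-3-methoxyphenyl]-4-{(R)-[3,4-bis(benzyloxy)phenyl][(tert-butyldimethylsilyl)oxy]methyl}oxolane-3-carboxylate
Product: 20 {(2S,3R,4S)-2-[4-(benzyloxy)-3-methoxyphenyl]-4-{(R)-[3,4-bis(benzyloxy)phenyl][(tert-butyldimethylsilyl)oxy]methyl}oxolan-3-yl}methanol
Conditions: LiAlH4, THF, 0 °C to rt; Fieser work-up
Reagents that add atoms: none
Why: Hydride reduction of an ester to the primary alcohol; the ethers and the silyl ether are inert to LiAlH4 and C3 is no longer epimerisable afterwards.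

Step 13
Reactants: 20 {(2S,3R,4S)-2-[4-(benzyloxy)-3-methoxyphenyl]-4-{(R)-[3,4-bis(benzyloxy)phenyl][(tert-butyldimethylsilyl)oxy]methyl}oxolan-3-yl}methanol
Product: 21 (R)-[3,4-bis(benzyloxy)phenyl]{(3S,4R,5S)-5-[4-(benzyloxy)-3-methoxyphenyl]-4-(hydroxymethyl)oxolan-3-yl}methanol
Conditions: Bu4NF, THF, 0 °C to rt
Reagents that add atoms: none
Why: Fluoride cleavage of a secondary silyl ether under non-acidic conditions, so that the benzylic C7'–O bond is never exposed to ionising conditions.

Step 14
Reactants: 21 (R)-[3,4-bis(benzyloxy)phenyl]{(3S,4R,5S)-5-[4-(benzyloxy)-3-methoxyphenyl]-4-(hydroxymethyl)oxolan-3-yl}methanol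
Product: 22 4-{(R)-hydroxy[(3S,4R,5S)-5-(4-hydroxy-3-methoxyphenyl)-4-(hydroxymethyl)oxolan-3-yl]methyl}benzene-1,2-diol
Conditions: H2 (1 atm), 10% Pd/C, EtOAc–MeOH, rt; stopped after uptake of three equivalents
Reagents that add atoms: none
Why: Hydrogenolysis of three aryl benzyl ethers over Pd/C; in neutral solvent these should cleave much faster than the benzylic C2–O1 and C7'–OH bonds, and the product is isolated by filtration without acid or base.

## Compound list

1 | di-tert-butyl malonate | CC(C)(C)OC(=O)CC(=O)OC(C)(C)C | starting material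
2 | (R)-epichlorohydrin, (2R)-2-(chloromethyl)oxirane | ClC[C@H]1CO1 | starting material
3 | di-tert-butyl 2-{[(2R)-oxiran-2-yl]methyl}propanedioate | CC(C)(C)OC(=O)C(C[C@@H]1CO1)C(=O)OC(C)(C)C | intermediate (not isolated)
4 | tert-butyl (1R,5R)-2-oxo-3-oxabicyclo[3.1.0]hexane-1-carboxylate | CC(C)(C)OC(=O)[C@]12C[C@H]1COC2=O | intermediate
5 | tert-butyl (1R,2R)-2-(hydroxymethyl)-1-[methoxy(methyl)carbamoyl]cyclopropane-1-carboxylate | CC(C)(C)OC(=O)[C@@]1(C[C@H]1CO)C(=O)N(C)OC | intermediate
6 | tert-butyl (1R,2R)-2-formyl-1-[methoxy(methyl)carbamoyl]cyclopropane-1-carboxylate | CC(C)(C)OC(=O)[C@@]1(C[C@H]1C=O)C(=O)N(C)OC | intermediate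
7 | 1,2-bis(benzyloxy)-4-bromobenzene | Brc1ccc(OCc2ccccc2)c(OCc2ccccc2)c1 | starting material
8 | [3,4-bis(benzyloxy)phenyl]magnesium bromide | Br[Mg]c1ccc(OCc2ccccc2)c(OCc2ccccc2)c1 | intermediate (not isolated)
9 | tert-butyl (1R,2R)-2-{[3,4-bis(benzyloxy)phenyl](hydroxy)methyl}-1-[methoxy(methyl)carbamoyl]cyclopropane-1-carboxylate, both carbinol epimers | CC(C)(C)OC(=O)[C@@]1(C[C@H]1C(O)c1ccc(OCc2ccccc2)c(OCc2ccccc2)c1)C(=O)N(C)OC | intermediate
10 | tert-butyl (1R,2R)-2-[3,4-bis(benzyloxy)benzoyl]-1-[methoxy(methyl)carbamoyl]cyclopropane-1-carboxylate | CC(C)(C)OC(=O)[C@@]1(C[C@H]1C(=O)c1ccc(OCc2ccccc2)c(OCc2ccccc2)c1)C(=O)N(C)OC | intermediate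
11 | tert-butyl (1R,2R)-2-{(R)-[3,4-bis(benzyloxy)phenyl](hydroxy)methyl}-1-[methoxy(methyl)carbamoyl]cyclopropane-1-carboxylate | CC(C)(C)OC(=O)[C@@]1(C[C@H]1[C@@H](O)c1ccc(OCc2ccccc2)c(OCc2ccccc2)c1)C(=O)N(C)OC | intermediate
12 | tert-butyl (1R,2R)-2-{(R)-[3,4-bis(benzyloxy)phenyl][(tert-butyldimethylsilyl)oxy]methyl}-1-[methoxy(methyl)carbamoyl]cyclopropane-1-carboxylate | CC(C)(C)OC(=O)[C@@]1(C[C@H]1[C@@H](O[Si](C)(C)C(C)(C)C)c1ccc(OCc2ccccc2)c(OCc2ccccc2)c1)C(=O)N(C)OC | intermediate
13 | 1-(benzyloxy)-4-bromo-2-methoxybenzene | COc1cc(Br)ccc1OCc1ccccc1 | starting material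
14 | [4-(benzyloxy)-3-methoxyphenyl]lithium | [Li]c1ccc(OCc2ccccc2)c(OC)c1 | intermediate (not isolated)
15 | tert-butyl (1R,2R)-1-[4-(benzyloxy)-3-methoxybenzoyl]-2-{(R)-[3,4-bis(benzyloxy)phenyl][(tert-butyldimethylsilyl)oxy]methyl}cyclopropane-1-carboxylate | CC(C)(C)OC(=O)[C@@]1(C[C@H]1[C@@H](O[Si](C)(C)C(C)(C)C)c1ccc(OCc2ccccc2)c(OCc2ccccc2)c1)C(=O)c1ccc(OCc2ccccc2)c(OC)c1 | intermediate
16 | sodium enolate of tert-butyl (3R,4R)-2-[4-(benzyloxy)-3-methoxybenzoyl]-4-[3,4-bis(benzyloxy)phenyl]-4-[(tert-butyldimethylsilyl)oxy]-3-(iodomethyl)butanoate | CC(C)(C)OC(=O)C(=C([O-])c1ccc(OCc2ccccc2)c(OC)c1)[C@@H](CI)[C@@H](O[Si](C)(C)C(C)(C)C)c1ccc(OCc2ccccc2)c(OCc2ccccc2)c1.[Na+] | intermediate (not isolated)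
17 | tert-butyl (4S)-2-[4-(benzyloxy)-3-methoxyphenyl]-4-{(R)-[3,4-bis(benzyloxy)phenyl][(tert-butyldimethylsilyl)oxy]methyl}-4,5-dihydrofuran-3-carboxylate | COc1cc(C2=C(C(=O)OC(C)(C)C)[C@H]([C@@H](O[Si](C)(C)C(C)(C)C)c3ccc(OCc4ccccc4)c(OCc4ccccc4)c3)CO2)ccc1OCc1ccccc1 | intermediate
18 | tert-butyl (2S,3R,4S)-2-[4-(benzyloxy)-3-methoxyphenyl]-4-{(R)-[3,4-bis(benzyloxy)phenyl][(tert-butyldimethylsilyl)oxy]methyl}oxolane-3-carboxylate (all-cis) | COc1cc([C@H]2OC[C@@H]([C@@H](O[Si](C)(C)C(C)(C)C)c3ccc(OCc4ccccc4)c(OCc4ccccc4)c3)[C@H]2C(=O)OC(C)(C)C)ccc1OCc1ccccc1 | intermediate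
19 | tert-butyl (2S,3S,4S)-2-[4-(benzyloxy)-3-methoxyphenyl]-4-{(R)-[3,4-bis(benzyloxy)phenyl][(tert-butyldimethylsilyl)oxy]methyl}oxolane-3-carboxylate (all-trans) | COc1cc([C@H]2OC[C@@H]([C@@H](O[Si](C)(C)C(C)(C)C)c3ccc(OCc4ccccc4)c(OCc4ccccc4)c3)[C@@H]2C(=O)OC(C)(C)C)ccc1OCc1ccccc1 | intermediate
20 | {(2S,3R,4S)-2-[4-(benzyloxy)-3-methoxyphenyl]-4-{(R)-[3,4-bis(benzyloxy)phenyl][(tert-butyldimethylsilyl)oxy]methyl}oxolan-3-yl}methanol | COc1cc([C@H]2OC[C@@H]([C@@H](O[Si](C)(C)C(C)(C)C)c3ccc(OCc4ccccc4)c(OCc4ccccc4)c3)[C@@H]2CO)ccc1OCc1ccccc1 | intermediate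
21 | (R)-[3,4-bis(benzyloxy)phenyl]{(3S,4R,5S)-5-[4-(benzyloxy)-3-methoxyphenyl]-4-(hydroxymethyl)oxolan-3-yl}methanol | COc1cc([C@H]2OC[C@@H]([C@@H](O)c3ccc(OCc4ccccc4)c(OCc4ccccc4)c3)[C@@H]2CO)ccc1OCc1ccccc1 | intermediate
22 | 4-{(R)-hydroxy[(3S,4R,5S)-5-(4-hydroxy-3-methoxyphenyl)-4-(hydroxymethyl)oxolan-3-yl]methyl}benzene-1,2-diol | COc1cc([C@H]2OC[C@@H]([C@@H](O)c3ccc(O)c(O)c3)[C@@H]2CO)ccc1O | target

## Step count and least certain steps

Total: 14 steps. Longest linear sequence: 14 steps, from 1 and 2 to 22; bromides 7 and 13 enter as purchased materials.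

**Step 9 (key step).** The likeliest failure is a stalled rearrangement. Re-closure of the iodo enolate through carbon is the fast, reversible path, and closure through oxygen may be slow at temperatures the silyl ether tolerates. Forcing could then bring in opening at the substituted carbon or loss of the silyl group. The fallback separates opening from closure. It sets out from 15: NaI with acetic acid in DMF protonates the enolate as it forms, and the neutral tert-butyl (3R,4R)-2-[4-(benzyloxy)-3-methoxybenzoyl]-4-[3,4-bis(benzyloxy)phenyl]-4-[(tert-butyldimethylsilyl)oxy]-3-(iodomethyl)butanoate F1 is isolated. Silver carbonate Ag2CO3 in acetonitrile then pulls off iodide with participation of the ketone oxygen; the cyclic oxocarbenium ion loses its α-proton, and the sequence rejoins the route at 17.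

**Step 10.** The tetrasubstituted donor–acceptor alkene may take up hydrogen slowly over platinum, and forcing may cost benzyl ethers or facial selectivity. The fallback accepts the loss of the benzyl groups and finishes without them. It sets out from 17: hydrogen over Pd(OH)2/C in EtOAc–MeOH saturates the alkene and removes all three benzyl groups to give the all-cis triphenol ester F2. Excess KOtBu under argon epimerises C3 to the all-trans triphenol ester F3. Excess LiAlH4 gives the silyl-protected tetraol F4. HF·pyridine buffered with pyridine in THF then removes the silyl group, and the sequence rejoins the route at 22.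

**Step 8.** The amide sits on a quaternary carbon beside a bulky cis side chain and may resist the aryllithium. The same fallback applies if 11 lactonises before it can be silylated in step 7. It sets out from 11: mild acid (pyridinium p-toluenesulfonate, toluene, 50 °C) closes the hydroxy amide to the bicyclic lactone F5. Aryllithium 14 adds once to the exposed lactone carbonyl at −78 °C to give the hydroxy ketone F6, which may rest partly as its cyclic hemiketal. Silylation of the open form with TBSOTf and 2,6-lutidine rejoins the route at 15.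

**Step 6.** The substituted cyclopropyl group may not be read cleanly as the small group, or the catalyst may be mismatched with the ring stereocentres, giving poor facial selectivity. The fallback sets C7' in the C–C bond-forming event instead. It sets out from 6 and from Grignard reagent 8: quenching 8 with B(OMe)3 and hydrolysis gives [3,4-bis(benzyloxy)phenyl]boronic acid F7. Transmetalation of F7 with Et2Zn and addition to 6 in the presence of a chiral amino alcohol ligand, chosen to deliver the aryl group to the Si face of the aldehyde, would give the (R)-carbinol directly. This rejoins the route at 11 and bypasses steps 4 and 5.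

## Further compounds

F1 | step 9 | tert-butyl (3R,4R)-2-[4-(benzyloxy)-3-methoxybenzoyl]-4-[3,4-bis(benzyloxy)phenyl]-4-[(tert-butyldimethylsilyl)oxy]-3-(iodomethyl)butanoate | CC(C)(C)OC(=O)C(C(=O)c1ccc(OCc2ccccc2)c(OC)c1)[C@@H](CI)[C@@H](O[Si](C)(C)C(C)(C)C)c1ccc(OCc2ccccc2)c(OCc2ccccc2)c1
F2 | step 10 | tert-butyl (2S,3R,4S)-4-{(R)-[(tert-butyldimethylsilyl)oxy](3,4-dihydroxyphenyl)methyl}-2-(4-hydroxy-3-methoxyphenyl)oxolane-3-carboxylate | COc1cc([C@H]2OC[C@@H]([C@@H](O[Si](C)(C)C(C)(C)C)c3ccc(O)c(O)c3)[C@H]2C(=O)OC(C)(C)C)ccc1O
F3 | step 10 | tert-butyl (2S,3S,4S)-4-{(R)-[(tert-butyldimethylsilyl)oxy](3,4-dihydroxyphenyl)methyl}-2-(4-hydroxy-3-methoxyphenyl)oxolane-3-carboxylate | COc1cc([C@H]2OC[C@@H]([C@@H](O[Si](C)(C)C(C)(C)C)c3ccc(O)c(O)c3)[C@@H]2C(=O)OC(C)(C)C)ccc1O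
F4 | step 10 | 4-{(R)-[(tert-butyldimethylsilyl)oxy][(3S,4R,5S)-5-(4-hydroxy-3-methoxyphenyl)-4-(hydroxymethyl)oxolan-3-yl]methyl}benzene-1,2-diol | COc1cc([C@H]2OC[C@@H]([C@@H](O[Si](C)(C)C(C)(C)C)c3ccc(O)c(O)c3)[C@@H]2CO)ccc1O
F5 | step 8 | tert-butyl (1R,4R,5R)-4-[3,4-bis(benzyloxy)phenyl]-2-oxo-3-oxabicyclo[3.1.0]hexane-1-carboxylate | CC(C)(C)OC(=O)[C@]12C[C@H]1[C@H](c1ccc(OCc3ccccc3)c(OCc3ccccc3)c1)OC2=O
F6 | step 8 | tert-butyl (1R,2R)-1-[4-(benzyloxy)-3-methoxybenzoyl]-2-{(R)-[3,4-bis(benzyloxy)phenyl](hydroxy)methyl}cyclopropane-1-carboxylate | CC(C)(C)OC(=O)[C@@]1(C[C@H]1[C@@H](O)c1ccc(OCc2ccccc2)c(OCc2ccccc2)c1)C(=O)c1ccc(OCc2ccccc2)c(OC)c1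
F7 | step 6 | [3,4-bis(benzyloxy)phenyl]boronic acid | OB(O)c1ccc(OCc2ccccc2)c(OCc2ccccc2)c1
A1 | alternative 1 | 4-(benzyloxy)-3-methoxybenzaldehyde | COc1cc(C=O)ccc1OCc1ccccc1
A2 | alternative 1 | methyl (2Z)-4-(benzyloxy)-2-[(4,4,5,5-tetramethyl-1,3,2-dioxaborolan-2-yl)methyl]but-2-enoate | COC(=O)/C(CB1OC(C)(C)C(C)(C)O1)=C\COCc1ccccc1
A3 | alternative 1 | (4R,5S)-5-[4-(benzyloxy)-3-methoxyphenyl]-4-[(benzyloxy)methyl]-3-methylideneoxolan-2-one | COc1cc([C@H]2OC(=O)C(=C)[C@@H]2COCc2ccccc2)ccc1OCc1ccccc1
A4 | alternative 2 | 4-[(1S,2R,3E)-2-(acetoxymethyl)-4-(3,4-diacetoxyphenyl)-1-hydroxybut-3-en-1-yl]-2-methoxyphenyl acetate | COc1cc([C@@H](O)[C@@H](COC(C)=O)/C=C/c2ccc(OC(C)=O)c(OC(C)=O)c2)ccc1OC(C)=O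
A5 | alternative 2 | formaldehyde | C=O
A6 | alternative 2 | 4-{(R)-acetoxy[(3S,4R,5S)-5-(4-acetoxy-3-methoxyphenyl)-4-(acetoxymethyl)oxolan-3-yl]methyl}-1,2-phenylene diacetate | COc1cc([C@H]2OC[C@@H]([C@@H](OC(C)=O)c3ccc(OC(C)=O)c(OC(C)=O)c3)[C@@H]2COC(C)=O)ccc1OC(C)=O
A7 | alternative 3 | 4-[(2R,3E)-5-(benzyloxy)-1,2-dihydroxypent-3-en-2-yl]-1,2-phenylene bis(2,2-dimethylpropanoate) | OC[C@@](O)(/C=C/COCc1ccccc1)c1ccc(OC(=O)C(C)(C)C)c(OC(=O)C(C)(C)C)c1
A8 | alternative 3 | 4-{(3S,4R,5S)-5-[4-(benzyloxy)-3-methoxyphenyl]-4-[(benzyloxy)methyl]oxolane-3-carbonyl}-1,2-phenylene bis(2,2-dimethylpropanoate) | COc1cc([C@H]2OC[C@@H](C(=O)c3ccc(OC(=O)C(C)(C)C)c(OC(=O)C(C)(C)C)c3)[C@@H]2COCc2ccccc2)ccc1OCc1ccccc1
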